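## Retrosynthetic overview
1. Pyran numbering: O1, C2 (CH3), C3 (CH2OH), C4 (CH2CO2R), C5 (CO2Me), C6 (=CH–O).
2. Key disconnection: the enol-ether bond O1–C6. A chiral secondary alkoxide adds to C6 of methyl coumalate and the pyrone opens. The pyrone supplies C4, C5, C6, the CO2Me group and the acetic acid arm, with the two carboxyls already differentiated.
3. Second C–O disconnection: the acyl–O bond to unprotected hydroxytyrosol (Mitsunobu).
4. Last disconnection: C3–C4, closed by a reductive epoxide-opening radical 6-exo cyclisation that also liberates the CH2OH group. C2 comes from a Sharpless kinetic resolution and controls C3 and C4.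
5. Ring order: the oxirane is made first (step 1), the purchased pyrone is opened (step 2), and the dihydropyran is closed last (step 4) as the oxirane is consumed. The catechol ring is bought.

Assumption: racemic but-3-en-2-ol, methyl coumalate, hydroxytyrosol and D-(−)-diisopropyl tartrate are taken as cheap catalogue chemicals.

## Route

Step 1
Reactants: 1 (±)-but-3-en-2-ol
Product: 2 (2R,3S)-3,4-epoxybutan-2-ol
Conditions: Ti(OiPr)4 (0.2 equiv), D-(−)-DIPT (0.24 equiv), TBHP (0.45 equiv, decane), 4 Å MS, CH2Cl2, −20 °C; non-aqueous work-up, distillation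
Reagents that add atoms: tert-butyl hydroperoxide, CC(C)(C)OO
Why: Sharpless asymmetric epoxidation run as a kinetic resolution: with the D-(−)-tartrate catalyst the (R)-alcohol is the fast-reacting enantiomer and is epoxidised erythro-selectively, so stopping near 45% conversion gives (2R,3S)-2, whose carbinol centre becomes C2 (R) of the target, while the oxirane centre is only a radical precursor and is planarised in step 4.

Step 2
Reactants: 2 (2R,3S)-3,4-epoxybutan-2-ol; 3 methyl coumalate (methyl 2-oxo-2H-pyran-5-carboxylate)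
Product: 7 (2Z,4E)-4-(methoxycarbonyl)-5-{(1R)-1-[(2S)-oxiran-2-yl]ethoxy}penta-2,4-dienoic acid, via lithium alkoxide 4 (not isolated), via C6 adduct 5 (not isolated), via lithium carboxylate 6 (not isolated)
Conditions: LiHMDS (0.98 equiv), THF, −78 °C; cannulate into 3 (1.1 equiv), THF, −78 to −30 °C; cold 0.5 M HCl to pH 3, EtOAc; use at once
Reagents that add atoms: none
Why: Proposed new method: a stoichiometric chiral secondary alkoxide serves as the nucleophile in a 1,6-oxa-conjugate addition/ring-opening of a 2-pyrone, in which alkoxide 4 attacks C6 of 3 (doubly activated as the β-carbon of the acrylate and the δ-carbon of the dienolide) to give 5, whose ring C6–O bond breaks by E1cB/retro-oxa-6π opening because carboxylate is a far better leaving group than the incoming alkoxide, so the O1–C6 bond forms irreversibly, the two carboxyls emerge differentiated (free acid versus methyl ester), the push–pull enol ether settles as the E isomer (alkoxy trans to CO2Me, as in β-methoxyacrylates) that places O1 cis to the future C4, attack at the lactone carbonyl is harmless because that adduct re-closes to 3 on acidification, and the carbinol C–O bond of 2 is never broken so C2 stays R; the closest known reaction types are the 1,6-addition/ring-opening of methyl coumalate by Grignard reagents, stabilised carbanions and amines and its solvolysis in acidic methanol, none of which uses a functionalised alcohol as the limiting partner.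

Step 3
Reactants: 7 (2Z,4E)-4-(methoxycarbonyl)-5-{(1R)-1-[(2S)-oxiran-2-yl]ethoxy}penta-2,4-dienoic acid; 8 hydroxytyrosol (2-(3,4-dihydroxyphenyl)ethanol)
Product: 10 2-(3,4-dihydroxyphenyl)ethyl (2Z,4E)-4-(methoxycarbonyl)-5-{(1R)-1-[(2S)-oxiran-2-yl]ethoxy}penta-2,4-dienoate, via alkoxyphosphonium carboxylate 9 (not isolated)
Conditions: PPh3 (1.3 equiv), DIAD (1.3 equiv, premixed at 0 °C), then 7 and 8 (1.05 equiv), THF, 0 °C to rt
Reagents that add atoms: none
Why: Mitsunobu esterification: the primary alcohol of 8 is activated as alkoxyphosphonium 9 and displaced by the carboxylate of 7, which is far more acidic than the catechol OH groups, so the phenols need no protection, the acid is never turned into an acyl donor (no return to pyrone 3), the oxirane and enol ether are untouched, and no stereocentre is involved.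

Step 4
Reactants: 10 2-(3,4-dihydroxyphenyl)ethyl (2Z,4E)-4-(methoxycarbonyl)-5-{(1R)-1-[(2S)-oxiran-2-yl]ethoxy}penta-2,4-dienoate
Product: 13 methyl (2R,3R,4S)-4-{2-[2-(3,4-dihydroxyphenyl)ethoxy]-2-oxoethyl}-3-(hydroxymethyl)-2-methyl-3,4-dihydro-2H-pyran-5-carboxylate, via open titanoxy radical 11 (not isolated), via cyclised ester radical 12 (not isolated)
Conditions: Cp2TiCl2 (20 mol %), Mn powder (3 equiv), 2,4,6-collidine·HCl (3 equiv), degassed THF (0.01 M), rt, 10 added over 4 h; pH 5 buffer work-up
Reagents that add atoms: none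
Why: Nugent–RajanBabu/Gansäuer reductive epoxide opening followed by a Giese-type 6-exo-trig radical cyclisation: Cp2TiCl (trivalent titanium, regenerated by Mn) cleaves the oxirane C–O bond at the more substituted carbon to give the nucleophilic secondary radical 11, which adds to the enoate β-carbon (C4) through a chair-like transition state with the C2 methyl, the bulky C3 CH2O[Ti] group and the C4 side chain all pseudo-equatorial, so the fixed C2 (R) centre sets C3 (R) and C4 (S) as the all-trans array, after which 12 is reduced by a second Cp2TiCl and protonated by collidinium chloride, a buffer that also cleaves the Ti–O bonds, should keep the catechol protonated and should be too mild to lactonise the δ-hydroxy ester.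

## Compound list
1 | (±)-but-3-en-2-ol | CC(O)C=C | starting material
2 | (2R,3S)-3,4-epoxybutan-2-ol, i.e. (1R)-1-[(2S)-oxiran-2-yl]ethanol | C[C@@H](O)[C@@H]1CO1 | intermediate
3 | methyl coumalate | COC(=O)C1=COC(=O)C=C1 | starting material
4 | lithium (1R)-1-[(2S)-oxiran-2-yl]ethanolate | C[C@@H]([O-])[C@@H]1CO1.[Li+] | intermediate
5 | lithium dienolate from addition of 4 to C6 of 3 (C6 epimers) | COC(=O)C1=CC=C([O-])OC1O[C@H](C)[C@@H]2CO2.[Li+] | intermediate
6 | lithium salt of acid 7 | [Li+].[O-]C(=O)/C=C\C(C(=O)OC)=C/O[C@H](C)[C@@H]1CO1 | intermediate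
7 | (2Z,4E)-4-(methoxycarbonyl)-5-{(1R)-1-[(2S)-oxiran-2-yl]ethoxy}penta-2,4-dienoic acid | OC(=O)/C=C\C(C(=O)OC)=C/O[C@H](C)[C@@H]1CO1 | intermediate
8 | hydroxytyrosol | OCCc1ccc(O)c(O)c1 | starting material
9 | [2-(3,4-dihydroxyphenyl)ethoxy]triphenylphosphonium salt of the carboxylate of 7 | Oc1ccc(CCO[P+](c2ccccc2)(c2ccccc2)c2ccccc2)cc1O.[O-]C(=O)/C=C\C(C(=O)OC)=C/O[C@H](C)[C@@H]1CO1 | intermediate
10 | 2-(3,4-dihydroxyphenyl)ethyl (2Z,4E)-4-(methoxycarbonyl)-5-{(1R)-1-[(2S)-oxiran-2-yl]ethoxy}penta-2,4-dienoate | COC(=O)C(/C=C\C(=O)OCCc1ccc(O)c(O)c1)=C/O[C@H](C)[C@@H]1CO1 | intermediate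
11 | open secondary C3 radical carrying CH2O–TiClCp2 (Cp drawn σ-bonded) | COC(=O)C(/C=C\C(=O)OCCc1ccc(O)c(O)c1)=C/O[C@H](C)[CH]CO[Ti](Cl)(C1C=CC=C1)C1C=CC=C1 | intermediate
12 | cyclised dihydropyran with the radical α to the side-chain ester | COC(=O)C1=CO[C@H](C)[C@@H](CO[Ti](Cl)(C2C=CC=C2)C2C=CC=C2)[C@@H]1[CH]C(=O)OCCc1ccc(O)c(O)c1 | intermediate
13 | methyl (2R,3R,4S)-4-{2-[2-(3,4-dihydroxyphenyl)ethoxy]-2-oxoethyl}-3-(hydroxymethyl)-2-methyl-3,4-dihydro-2H-pyran-5-carboxylate | COC(=O)C1=CO[C@H](C)[C@@H](CO)[C@@H]1CC(=O)OCCc1ccc(O)c(O)c1 | target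

## Step count and risks
Total steps: 4, with no protecting groups. Longest linear sequence: 4 (1 → 2 → 7 → 10 → 13).

**Step 2, the proposed new step, is the most uncertain.**
- Failure modes: the alkoxide may attack the lactone carbonyl instead of C6. Alkoxide 4 may undergo Payne migration if it warms. The enol ether may form as an E/Z mixture. The free (2Z)-acid 7 can slowly revert to 3 and 2.
- The fallback uses known chemistry only. It sets out from 2 and 8 and rejoins the route at 12. Amine-catalysed oxa-Michael addition of 2 to methyl propiolate (N-methylmorpholine, CH2Cl2) gives methyl (E)-3-{(1R)-1-[(2S)-oxiran-2-yl]ethoxy}prop-2-enoate F1. Iodination–elimination (NIS, AcOH, then Et3N) gives methyl (Z)-2-iodo-3-{(1R)-1-[(2S)-oxiran-2-yl]ethoxy}prop-2-enoate F2. Acylation of 8 by vinyl acrylate with immobilised Candida antarctica lipase B gives 2-(3,4-dihydroxyphenyl)ethyl prop-2-enoate F3. A Heck coupling of F2 and F3 (Pd(OAc)2, Bu4NCl, NaHCO3, DMF, 50 °C, argon) gives 2-(3,4-dihydroxyphenyl)ethyl (2E,4E)-4-(methoxycarbonyl)-5-{(1R)-1-[(2S)-oxiran-2-yl]ethoxy}penta-2,4-dienoate F4. Under the conditions of step 4 this gives the (2E) open titanoxy radical F5. That radical closes to 12, because the enoate geometry is lost at that point.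

**Step 4 is next.**
- Failure modes: radical 11 may be reduced or deoxygenated before it cyclises. The diastereoselectivity at C3 cannot be corrected afterwards. The catechol may bind tetravalent titanium. The product can lactonise with loss of hydroxytyrosol.
- The fallback sets out from 10 and comes back at 13. It replaces the radical closure by a polar, thermodynamically controlled one. Meinwald rearrangement of the terminal oxirane (Cr(TPP)OTf, 2 mol %, 1,2-dichloroethane, rt) gives 2-(3,4-dihydroxyphenyl)ethyl (2Z,4E)-4-(methoxycarbonyl)-5-{[(2R)-4-oxobutan-2-yl]oxy}penta-2,4-dienoate F6. Enamine-mediated intramolecular Michael addition follows (matched enantiomer of α,α-diphenylprolinol trimethylsilyl ether, PhCO2H, CH2Cl2). The formyl-bearing C3 is epimerisable and the O1–C2 bond is reversible by retro-oxa-Michael/oxa-Michael. The mixture therefore drains to the all-trans closed-ring oleuropein aglycone, methyl (2R,3S,4S)-4-{2-[2-(3,4-dihydroxyphenyl)ethoxy]-2-oxoethyl}-3-formyl-2-methyl-3,4-dihydro-2H-pyran-5-carboxylate F7. Aldehyde-selective reduction (NaBH4, MeOH/CH2Cl2, −40 °C, AcOH quench) gives 13.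

**Step 1 is third.**
- Failure modes: the selectivity factor for a small terminal methyl carbinol is probably only moderate (my estimate), which would cap the ee of the epoxide product. In addition, 2 is volatile and water-soluble.
- The fallback sets out from 1 and comes back at 2. It resolves by recovery instead of by product formation. With L-(+)-DIPT, Ti(OiPr)4 and TBHP (0.65 equiv) the (S)-alcohol is consumed, and (R)-but-3-en-2-ol F8 is recovered in over 98% ee. A separate matched epoxidation of this alcohol (D-(−)-DIPT, Ti(OiPr)4, TBHP, −20 °C) gives 2 with a second stage of enantiomer enrichment, at the cost of one more step.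

## Further compounds
F1 | step 2 | methyl (E)-3-{(1R)-1-[(2S)-oxiran-2-yl]ethoxy}prop-2-enoate | COC(=O)/C=C/O[C@H](C)[C@@H]1CO1
F2 | step 2 | methyl (Z)-2-iodo-3-{(1R)-1-[(2S)-oxiran-2-yl]ethoxy}prop-2-enoate | COC(=O)/C(I)=C/O[C@H](C)[C@@H]1CO1
F3 | step 2 | 2-(3,4-dihydroxyphenyl)ethyl prop-2-enoate | C=CC(=O)OCCc1ccc(O)c(O)c1
F4 | step 2 | 2-(3,4-dihydroxyphenyl)ethyl (2E,4E)-4-(methoxycarbonyl)-5-{(1R)-1-[(2S)-oxiran-2-yl]ethoxy}penta-2,4-dienoate | COC(=O)C(/C=C/C(=O)OCCc1ccc(O)c(O)c1)=C/O[C@H](C)[C@@H]1CO1
F5 | step 2 | (2E) open titanoxy radical | COC(=O)C(/C=C/C(=O)OCCc1ccc(O)c(O)c1)=C/O[C@H](C)[CH]CO[Ti](Cl)(C1C=CC=C1)C1C=CC=C1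
F6 | step 4 | 2-(3,4-dihydroxyphenyl)ethyl (2Z,4E)-4-(methoxycarbonyl)-5-{[(2R)-4-oxobutan-2-yl]oxy}penta-2,4-dienoate | COC(=O)C(/C=C\C(=O)OCCc1ccc(O)c(O)c1)=C/O[C@H](C)CC=O
F7 | step 4 | methyl (2R,3S,4S)-4-{2-[2-(3,4-dihydroxyphenyl)ethoxy]-2-oxoethyl}-3-formyl-2-methyl-3,4-dihydro-2H-pyran-5-carboxylate | COC(=O)C1=CO[C@H](C)[C@@H](C=O)[C@@H]1CC(=O)OCCc1ccc(O)c(O)c1
F8 | step 1 | (R)-but-3-en-2-ol | C[C@@H](O)C=C
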